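## Retrosynthetic overview

1. The target is a (2R,3R)-trans-3-O-methyl dihydroflavonol. Functional-group operations alone lead back to a protected (2S)-flavanone: release of 5-OH, 2'-OH and 5'-OH, O-methylation of 3-OH, and oxygenation of C3 anti to ring B.
2. The plan rests on C2 of ring C. It is benzylic, bound to O1 and to C1' of ring B, and is the sixth atom of the chain C3–C4–C4a–C8a–O1–C2. Cutting C2–C3 turns it into the OCH2 of an aryl benzyl ether with two enantiotopic, doubly activated hydrogens.
3. Key disconnection C2–C3: a chiral dirhodium acyl carbene at C3 inserts into one C2–H bond, which closes ring C and sets C2. C3 follows by substrate control.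
4. The diazoketone comes from the methyl ketone by detrifluoroacetylative diazo transfer. The O1–C2 bond comes from a Mitsunobu coupling of the ring A acetophenone (from 3,4,5-trimethoxyphenol) with the ring B benzyl alcohol (from methoxyhydroquinone).
5. Ring order: rings A and B are bought as arenes, and ring C is the only ring made.

Key step: step 7

Assumption: the sense of induction of Rh2(PTTL)4 on this substrate cannot be predicted with confidence; its two enantiomers are equally available, and the one that gives the (2S)-flavanone is chosen by trial (flavonoid numbering O1, C2, C3, C4, C4a, C5–C8, C8a, primed ring B is used throughout).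

## Route

Step 1
Reactants: 1 methoxyhydroquinone (2-methoxybenzene-1,4-diol)
Product: 2 1,4-bis(benzyloxy)-2-methoxybenzene
Conditions: BnBr (2.3 equiv), K2CO3 (3 equiv), DMF, N2, rt → 50 °C
Reagents that add atoms: benzyl bromide, BrCc1ccccc1
Why: Williamson ether synthesis of both phenoxides with a reactive primary benzylic halide, with air excluded so that the hydroquinone is capped before it can oxidise.

Step 2
Reactants: 2 1,4-bis(benzyloxy)-2-methoxybenzene
Product: 4 2,5-bis(benzyloxy)-4-methoxybenzaldehyde, via aryl iminium salt 3 (not isolated)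
Conditions: POCl3, DMF, 0 → 50 °C; then ice/H2O
Reagents that add atoms: N,N-dimethylformamide, CN(C)C=O; water, O
Why: Vilsmeier–Haack formylation, which should go to the one unhindered position activated by two oxygens (para to OMe, ortho to OBn), as is usual for 1,2,4-trialkoxybenzenes.

Step 3
Reactants: 4 2,5-bis(benzyloxy)-4-methoxybenzaldehyde
Product: 5 [2,5-bis(benzyloxy)-4-methoxyphenyl]methanol
Conditions: NaBH4, MeOH/THF, 0 °C
Reagents that add atoms: none
Why: Borohydride reduction of an aromatic aldehyde to the primary benzylic alcohol, which leaves the aryl ethers untouched.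

Step 4
Reactants: 6 3,4,5-trimethoxyphenol
Product: 7 1-(6-hydroxy-2,3,4-trimethoxyphenyl)ethanone
Conditions: AcOH, BF3·OEt2, 85 °C; then H2O
Reagents that add atoms: acetic acid, CC(=O)O
Why: BF3-promoted Friedel–Crafts acylation ortho to the phenol; the two free ring positions are equivalent by symmetry, and the hydrogen-bonded product is deactivated towards a second acylation.

Step 5
Reactants: 5 [2,5-bis(benzyloxy)-4-methoxyphenyl]methanol; 7 1-(6-hydroxy-2,3,4-trimethoxyphenyl)ethanone
Product: 9 1-{2-[2,5-bis(benzyloxy)-4-methoxybenzyloxy]-4,5,6-trimethoxyphenyl}ethanone, via alkoxyphosphonium aryloxide 8 (not isolated)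
Conditions: PPh3, DIAD, THF, 0 °C → rt
Reagents that add atoms: none
Why: Mitsunobu etherification of an acidic phenol with a primary benzylic alcohol, which forms O1–C2 under neutral conditions and avoids the unstable trialkoxybenzyl halide.

Step 6
Reactants: 9 1-{2-[2,5-bis(benzyloxy)-4-methoxybenzyloxy]-4,5,6-trimethoxyphenyl}ethanone
Product: 12 1-{2-[2,5-bis(benzyloxy)-4-methoxybenzyloxy]-4,5,6-trimethoxyphenyl}-2-diazoethanone, via lithium enolate 10 (not isolated), via trifluoroacetyl ketone 11 (not isolated)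
Conditions: LiN(SiMe3)2, THF, −78 °C; CF3CO2CH2CF3, −78 °C; cold 5 % aq HCl wash; then MsN3, Et3N, H2O (1 equiv), MeCN, rt
Reagents that add atoms: methanesulfonyl azide, CS(=O)(=O)N=[N+]=[N-]
Why: Detrifluoroacetylative variant of the Regitz diazo transfer, in which the transient trifluoroacetyl group activates the methyl ketone towards the sulfonyl azide and then leaves as the N-sulfonyl trifluoroacetamide, because it carries the more electrophilic carbonyl group.

Step 7
Reactants: 12 1-{2-[2,5-bis(benzyloxy)-4-methoxybenzyloxy]-4,5,6-trimethoxyphenyl}-2-diazoethanone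
Product: 14 (2S)-2-[2,5-bis(benzyloxy)-4-methoxyphenyl]-5,6,7-trimethoxychroman-4-one, via Rh2(PTTL)4 carbene 13 (not isolated)
Conditions: Rh2(PTTL)4 [dirhodium tetrakis(N-phthaloyl-tert-leucinate)] (2 mol %, the enantiomer that delivers the (2S)-flavanone), 4 Å MS, toluene, 0 °C, 12 added by syringe pump over 6 h, final 0.01 M
Reagents that add atoms: none
Why: Rh2(PTTL)4 (divalent rhodium) binds the diazo carbon of 12 at an axial site, N2 leaves, and the electrophilic acyl carbene 13 meets one C2–H bond in a concerted but asynchronous three-centre transition state with hydride-transfer character, which forms C2–C3 and C3–H together and frees the catalyst. The closest known reaction type is the enantioselective intramolecular C–H insertion of 2-alkoxyaryl α-diazoketones next to the ether oxygen under chiral dirhodium carboxylates, which delivers chroman-4-ones. Ring C closes as a six-membered ring by 1,6-insertion along C3–C4–C4a–C8a–O1–C2, because the fifth atom, where such carbenes normally insert, is O1 and carries no hydrogen. C2 is the only new stereocentre and is set by the catalyst alone: the phthalimido walls of the four tert-leucinate ligands fix the orientation of the aroyl carbene, so that only one of the two enantiotopic C2 hydrogens can reach it while ring B points out of the pocket. Site selectivity is needed because the methyl hydrogens of the methoxy group at C5 also sit on a sixth atom (C3–C4–C4a–C5–O–CH3); the substrate should secure it, since C2–H is secondary, bound to O1 and benzylic to a ring whose ortho and para oxygen donors stabilise the developing positive charge, whereas the methyl C–H bonds are primary and an ylide at that methoxy oxygen has no good migrating group and reverts. Chemoselectivity against attack of O1 on the carbene (oxonium ylide, then Stevens 1,2-shift of the ring B benzyl group to a benzofuran-3-one) rests on the low basicity of O1, an aryl ether oxygen conjugated with the aroyl group, on the bulky carboxylate ligands, and on toluene, low temperature and slow addition, which also suppress intermolecular reaction at the PhCH2O groups.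

Step 8
Reactants: 14 (2S)-2-[2,5-bis(benzyloxy)-4-methoxyphenyl]-5,6,7-trimethoxychroman-4-one
Product: 16 (2S)-2-[2,5-bis(benzyloxy)-4-methoxyphenyl]-5,6,7-trimethoxy-4-(trimethylsilyloxy)-2H-chromene, via lithium enolate 15 (not isolated)
Conditions: TMSCl (3 equiv) present from the start, LiN(SiMe3)2 (1.2 equiv) added last, THF, −78 °C; pentane, filtration; kept cold and dark, used at once
Reagents that add atoms: chlorotrimethylsilane, C[Si](C)(C)Cl
Why: Silyl enol ether formation by kinetic deprotonation at C3 (the only enolisable position) under internal-quench conditions, where trapping of enolate 15 at −78 °C should outrun β-elimination of the ring A aryloxide, so that C2 keeps its configuration.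

Step 9
Reactants: 16 (2S)-2-[2,5-bis(benzyloxy)-4-methoxyphenyl]-5,6,7-trimethoxy-4-(trimethylsilyloxy)-2H-chromene
Product: 19 (2R,3R)-2-[2,5-bis(benzyloxy)-4-methoxyphenyl]-3-hydroxy-5,6,7-trimethoxychroman-4-one, via silyloxy epoxide 17 (not isolated), via 3-silyloxy ketone 18 (not isolated)
Conditions: DMDO (1.1 equiv, acetone), CH2Cl2, −40 → 0 °C; then 0.5 M aq citric acid, THF, 0 °C
Reagents that add atoms: dimethyldioxirane, CC1(C)OO1
Why: Rubottom oxidation, in which the dioxirane epoxidises the electron-rich C3=C4 enol ether on the face opposite the C2 aryl group, so that the new C3–O bond is trans to ring B (3R), and silyl migration followed by mild hydrolysis restores the ketone.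

Step 10
Reactants: 19 (2R,3R)-2-[2,5-bis(benzyloxy)-4-methoxyphenyl]-3-hydroxy-5,6,7-trimethoxychroman-4-one
Product: 20 (2R,3R)-2-[2,5-bis(benzyloxy)-4-methoxyphenyl]-3,5,6,7-tetramethoxychroman-4-one
Conditions: Me3OBF4, 1,8-bis(dimethylamino)naphthalene (Proton Sponge), 4 Å MS, CH2Cl2, 0 °C → rt
Reagents that add atoms: trimethyloxonium tetrafluoroborate, C[O+](C)C.F[B-](F)(F)F
Why: O-alkylation of the neutral alcohol with an oxonium salt, buffered by a non-nucleophilic base too hindered to enolise the ketone, so that neither C3 epimerisation nor opening of ring C should occur.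

Step 11
Reactants: 20 (2R,3R)-2-[2,5-bis(benzyloxy)-4-methoxyphenyl]-3,5,6,7-tetramethoxychroman-4-one
Product: 22 (2R,3R)-2-(2,5-dihydroxy-4-methoxyphenyl)-5-hydroxy-3,6,7-trimethoxychroman-4-one, via tris(dichloroboryl) ether 21 (not isolated)
Conditions: BCl3 (6 equiv), pentamethylbenzene (6 equiv), CH2Cl2, −78 → 0 °C; then H2O, argon
Reagents that add atoms: none
Why: Lewis-acid ether cleavage, in which BCl3 removes the aryl benzyl ethers at low temperature while pentamethylbenzene traps the benzyl cation by Friedel–Crafts alkylation, and on warming cleaves only the methyl ether at C5, the one that forms a six-membered chelate with C4=O; any reversible opening of C2–O1 should reclose to the more stable trans isomer under control of the untouched C3.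

## Compound list

1 | methoxyhydroquinone (2-methoxybenzene-1,4-diol) | COc1cc(O)ccc1O | starting material
2 | 1,4-bis(benzyloxy)-2-methoxybenzene | COc1cc(OCc2ccccc2)ccc1OCc1ccccc1 | intermediate
3 | [2,5-bis(benzyloxy)-4-methoxybenzylidene]dimethyliminium dichlorophosphate | COc1cc(OCc2ccccc2)c(C=[N+](C)C)cc1OCc1ccccc1.[O-]P(=O)(Cl)Cl | intermediate (not isolated)
4 | 2,5-bis(benzyloxy)-4-methoxybenzaldehyde | COc1cc(OCc2ccccc2)c(C=O)cc1OCc1ccccc1 | intermediate
5 | [2,5-bis(benzyloxy)-4-methoxyphenyl]methanol | COc1cc(OCc2ccccc2)c(CO)cc1OCc1ccccc1 | intermediate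
6 | 3,4,5-trimethoxyphenol | COc1cc(O)cc(OC)c1OC | starting material
7 | 1-(6-hydroxy-2,3,4-trimethoxyphenyl)ethanone | CC(=O)c1c(O)cc(OC)c(OC)c1OC | intermediate
8 | [2,5-bis(benzyloxy)-4-methoxybenzyloxy]triphenylphosphonium 2-acetyl-3,4,5-trimethoxyphenoxide | COc1cc(OCc2ccccc2)c(CO[P+](c2ccccc2)(c2ccccc2)c2ccccc2)cc1OCc1ccccc1.CC(=O)c1c([O-])cc(OC)c(OC)c1OC | intermediate (not isolated)
9 | 1-{2-[2,5-bis(benzyloxy)-4-methoxybenzyloxy]-4,5,6-trimethoxyphenyl}ethanone | CC(=O)c1c(OCc2cc(OCc3ccccc3)c(OC)cc2OCc2ccccc2)cc(OC)c(OC)c1OC | intermediate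
10 | lithium enolate of 9 | [Li+].[O-]C(=C)c1c(OCc2cc(OCc3ccccc3)c(OC)cc2OCc2ccccc2)cc(OC)c(OC)c1OC | intermediate (not isolated)
11 | 1-{2-[2,5-bis(benzyloxy)-4-methoxybenzyloxy]-4,5,6-trimethoxyphenyl}-4,4,4-trifluorobutane-1,3-dione | O=C(CC(=O)C(F)(F)F)c1c(OCc2cc(OCc3ccccc3)c(OC)cc2OCc2ccccc2)cc(OC)c(OC)c1OC | intermediate (not isolated)
12 | 1-{2-[2,5-bis(benzyloxy)-4-methoxybenzyloxy]-4,5,6-trimethoxyphenyl}-2-diazoethanone | [N-]=[N+]=CC(=O)c1c(OCc2cc(OCc3ccccc3)c(OC)cc2OCc2ccccc2)cc(OC)c(OC)c1OC | intermediate (key-step precursor)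
13 | carbene complex Rh2(PTTL)4=CH–C(O)Ar derived from 12 ([Rh] in the SMILES stands for the Rh2(PTTL)4 unit) | [Rh]=CC(=O)c1c(OCc2cc(OCc3ccccc3)c(OC)cc2OCc2ccccc2)cc(OC)c(OC)c1OC | intermediate (not isolated)
14 | (2S)-2-[2,5-bis(benzyloxy)-4-methoxyphenyl]-5,6,7-trimethoxychroman-4-one | COc1cc(OCc2ccccc2)c([C@@H]2CC(=O)c3c(OC)c(OC)c(OC)cc3O2)cc1OCc1ccccc1 | intermediate (key-step product)
15 | lithium enolate of 14, (2S) | COc1cc(OCc2ccccc2)c([C@@H]2C=C([O-])c3c(OC)c(OC)c(OC)cc3O2)cc1OCc1ccccc1.[Li+] | intermediate (not isolated)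
16 | (2S)-2-[2,5-bis(benzyloxy)-4-methoxyphenyl]-5,6,7-trimethoxy-4-(trimethylsilyloxy)-2H-chromene | COc1cc(OCc2ccccc2)c([C@@H]2C=C(O[Si](C)(C)C)c3c(OC)c(OC)c(OC)cc3O2)cc1OCc1ccccc1 | intermediate
17 | (2R,3R,4R)-2-[2,5-bis(benzyloxy)-4-methoxyphenyl]-3,4-epoxy-5,6,7-trimethoxy-4-(trimethylsilyloxy)chroman, oxirane oxygen anti to ring B | COc1cc(OCc2ccccc2)c([C@H]2Oc3cc(OC)c(OC)c(OC)c3[C@]4(O[Si](C)(C)C)O[C@H]24)cc1OCc1ccccc1 | intermediate (not isolated)
18 | (2R,3R)-2-[2,5-bis(benzyloxy)-4-methoxyphenyl]-5,6,7-trimethoxy-3-(trimethylsilyloxy)chroman-4-one | COc1cc(OCc2ccccc2)c([C@H]2Oc3cc(OC)c(OC)c(OC)c3C(=O)[C@@H]2O[Si](C)(C)C)cc1OCc1ccccc1 | intermediate (not isolated)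
19 | (2R,3R)-2-[2,5-bis(benzyloxy)-4-methoxyphenyl]-3-hydroxy-5,6,7-trimethoxychroman-4-one (2,3-trans) | COc1cc(OCc2ccccc2)c([C@H]2Oc3cc(OC)c(OC)c(OC)c3C(=O)[C@@H]2O)cc1OCc1ccccc1 | intermediate
20 | (2R,3R)-2-[2,5-bis(benzyloxy)-4-methoxyphenyl]-3,5,6,7-tetramethoxychroman-4-one | COc1cc(OCc2ccccc2)c([C@H]2Oc3cc(OC)c(OC)c(OC)c3C(=O)[C@@H]2OC)cc1OCc1ccccc1 | intermediate
21 | (2R,3R)-5,2',5'-tris(dichloroboryloxy) derivative of 22 (the boron at O5 chelated to C4=O) | COc1cc(OB(Cl)Cl)c([C@H]2Oc3cc(OC)c(OC)c(OB(Cl)Cl)c3C(=O)[C@@H]2OC)cc1OB(Cl)Cl | intermediate (not isolated)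
22 | (2R,3R)-2-(2,5-dihydroxy-4-methoxyphenyl)-5-hydroxy-3,6,7-trimethoxychroman-4-one (CNP0257825.1) | COc1cc(O)c([C@H]2Oc3cc(OC)c(OC)c(O)c3C(=O)[C@@H]2OC)cc1O | target

## Step count and risks

Total step count: 11.
Longest linear sequence: 10 steps (1, 2, 3, 5, 6, 7, 8, 9, 10, 11).

**Step 7 (most likely to fail).**
- Three things may go wrong. Attack of O1 on the carbene followed by benzyl migration may outrun insertion. Some insertion may take place at the methyl group on O5. The very electron-rich ring B may push the insertion towards a stepwise hydride transfer, which erodes the discrimination between the enantiotopic hydrogens.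
- The fallback sets out from 4 and 7 and comes back at 14.
- Claisen–Schmidt condensation (KOH, EtOH, rt) should give the chalcone (E)-3-[2,5-bis(benzyloxy)-4-methoxyphenyl]-1-(6-hydroxy-2,3,4-trimethoxyphenyl)prop-2-en-1-one F1.
- Intramolecular oxa-Michael addition (NaOAc, EtOH, reflux) should close it to the racemic flavanone rac-2-[2,5-bis(benzyloxy)-4-methoxyphenyl]-5,6,7-trimethoxychroman-4-one F2.
- A kinetic resolution by asymmetric transfer hydrogenation follows (Cp*RhCl[(R,R)-TsDPEN] or its mirror image, whichever consumes the (2R)-ketone, with HCO2H/Et3N in EtOAc). It should leave the (2S)-ketone 14 untouched. The other enantiomer is reduced to the cis alcohol (2R,4R)-2-[2,5-bis(benzyloxy)-4-methoxyphenyl]-5,6,7-trimethoxychroman-4-ol F3, which is removed by chromatography.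

**Step 11.**
- Further methyl ethers may be lost: the 3-OMe through chelation with C4=O, and the 6-OMe next to the boron chelate. Benzyl groups may be transferred onto the electron-rich rings. The C2–O1 bond, which ring B activates strongly, may ionise.
- The fallback sets out from 20 and comes back at 22. It separates the two cleavages.
- MgI2·OEt2 (toluene/Et2O, 50 °C) is a much weaker Lewis acid and acts only through the six-membered magnesium chelate. It should remove the 5-methyl group alone and give (2R,3R)-2-[2,5-bis(benzyloxy)-4-methoxyphenyl]-5-hydroxy-3,6,7-trimethoxychroman-4-one F4.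
- Neutral hydrogenolysis (H2, palladium on carbon, EtOAc) then releases the air-sensitive hydroquinone of 22 in the last operation.

**Step 8.**
- β-Elimination of the ring A aryloxide from the lithium enolate may open ring C and, on reclosure, racemise C2. The trimethylsilyl enol ether may also hydrolyse on handling.
- The fallback sets out from 14 and comes back at 19. It avoids any metal enolate by reversing the order of events.
- TBSOTf first silylates the carbonyl oxygen and Et3N then removes H3 (CH2Cl2, −78 → 0 °C). This should give the chromatographable (2S)-2-[2,5-bis(benzyloxy)-4-methoxyphenyl]-4-(tert-butyldimethylsilyloxy)-5,6,7-trimethoxy-2H-chromene F5.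
- DMDO should epoxidise it anti to ring B to (2R,3R,4R)-2-[2,5-bis(benzyloxy)-4-methoxyphenyl]-4-(tert-butyldimethylsilyloxy)-3,4-epoxy-5,6,7-trimethoxychroman F6.
- On warming, F6 rearranges to (2R,3R)-2-[2,5-bis(benzyloxy)-4-methoxyphenyl]-3-(tert-butyldimethylsilyloxy)-5,6,7-trimethoxychroman-4-one F7.
- HF·pyridine in THF then frees the 3-hydroxyl group of 19.

## Further compounds

F1 | step 7 | (E)-3-[2,5-bis(benzyloxy)-4-methoxyphenyl]-1-(6-hydroxy-2,3,4-trimethoxyphenyl)prop-2-en-1-one | COc1cc(OCc2ccccc2)c(/C=C/C(=O)c2c(O)cc(OC)c(OC)c2OC)cc1OCc1ccccc1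
F2 | step 7 | rac-2-[2,5-bis(benzyloxy)-4-methoxyphenyl]-5,6,7-trimethoxychroman-4-one | COc1cc(OCc2ccccc2)c(C2CC(=O)c3c(OC)c(OC)c(OC)cc3O2)cc1OCc1ccccc1
F3 | step 7 | (2R,4R)-2-[2,5-bis(benzyloxy)-4-methoxyphenyl]-5,6,7-trimethoxychroman-4-ol (2,4-cis) | COc1cc(OCc2ccccc2)c([C@H]2C[C@@H](O)c3c(OC)c(OC)c(OC)cc3O2)cc1OCc1ccccc1
F4 | step 11 | (2R,3R)-2-[2,5-bis(benzyloxy)-4-methoxyphenyl]-5-hydroxy-3,6,7-trimethoxychroman-4-one | COc1cc(OCc2ccccc2)c([C@H]2Oc3cc(OC)c(OC)c(O)c3C(=O)[C@@H]2OC)cc1OCc1ccccc1
F5 | step 8 | (2S)-2-[2,5-bis(benzyloxy)-4-methoxyphenyl]-4-(tert-butyldimethylsilyloxy)-5,6,7-trimethoxy-2H-chromene | COc1cc(OCc2ccccc2)c([C@@H]2C=C(O[Si](C)(C)C(C)(C)C)c3c(OC)c(OC)c(OC)cc3O2)cc1OCc1ccccc1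
F6 | step 8 | (2R,3R,4R)-2-[2,5-bis(benzyloxy)-4-methoxyphenyl]-4-(tert-butyldimethylsilyloxy)-3,4-epoxy-5,6,7-trimethoxychroman | COc1cc(OCc2ccccc2)c([C@H]2Oc3cc(OC)c(OC)c(OC)c3[C@]4(O[Si](C)(C)C(C)(C)C)O[C@H]24)cc1OCc1ccccc1
F7 | step 8 | (2R,3R)-2-[2,5-bis(benzyloxy)-4-methoxyphenyl]-3-(tert-butyldimethylsilyloxy)-5,6,7-trimethoxychroman-4-one | COc1cc(OCc2ccccc2)c([C@H]2Oc3cc(OC)c(OC)c(OC)c3C(=O)[C@@H]2O[Si](C)(C)C(C)(C)C)cc1OCc1ccccc1
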